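## Retrosynthetic overview

1. C40 = C15 + C10 + C15. Two Wittig olefinations (C-11'=C-12' first, C-11=C-12 last) join acetylenic phosphonium salt 17, dialdehyde 18 and triol phosphonium salt 28; both silyl ethers come off last.
2. Both C15 ends go back to one ring building block, allylic alcohol 9. Ring A (acetylenic end): CH2OH → CHO → C≡CH, then Sonogashira coupling with enol triflate 13. Ring B (triol end): Sharpless epoxidation anti to the C-3 oxygen, C3 extension, water opening of the oxirane at C-5 with inversion, C2 extension.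
3. The carbocycle of 9 is made once, by a formal [4+2] cycloaddition of the silyl dienol ether of mesityl oxide (C-4, C-3, C-2, C-1 with both C-1 methyls) and ethyl but-2-ynoate (C-5 with its methyl, C-6 with C-7). It forms the C-4–C-5 and C-6–C-1 bonds together; a ketoreductase then sets the C-3 carbinol centre that both rings share.
4. Enabling feature: in ring A the oxygen-bearing C-3' lies 1,4 (para) to the alkynyl-bearing sp2 carbon C-6', and the tetrasubstituted C-5'=C-6' bond sits between the C-4' methylene and the quaternary C-1'(CH3)2. This is the retron of a 2-oxydiene + alkynoate cycloaddition, and ring B (C-1 to C-6) has the same carbon pattern, so one adduct serves both rings.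
5. Ring order: the six-membered carbocycle (step 2), used as made for ring A and, after a temporary oxirane (steps 13–16), for ring B.

Key step: step 2

Assumption: the target SMILES is read as (3S,5S,6S,3'R) with an all-E chain (3-OH and 5-OH cis, 5-OH and 6-OH trans); (2E,4E,6E)-2,7-dimethylocta-2,4,6-trienedial and a ketoreductase screening panel are taken as purchasable.

## Route

Step 1
Reactants: 1 mesityl oxide (4-methylpent-3-en-2-one)
Product: 3 tert-butyl(dimethyl)[(4-methylpenta-1,3-dien-2-yl)oxy]silane, via lithium dienolate 2 (not isolated)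
Conditions: LiN(iPr)2, THF, −78 °C; TBSCl, DMPU, −78 °C → rt
Reagents that add atoms: tert-butyl(chloro)dimethylsilane (TBSCl), CC(C)(C)[Si](C)(C)Cl
Why: Kinetic deprotonation of the enone at the α'-methyl group by the hindered amide should give the cross-conjugated lithium dienolate, which is O-silylated (silyl enol ether formation) to the 2-silyloxydiene.

Step 2
Reactants: 3 tert-butyl(dimethyl)[(4-methylpenta-1,3-dien-2-yl)oxy]silane; 4 ethyl but-2-ynoate
Product: 6 ethyl 2,6,6-trimethyl-4-oxocyclohex-1-ene-1-carboxylate, via silyl enol ether cycloadduct 5 (not isolated)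
Conditions: EtAlCl2 (0.3 equiv), CH2Cl2, −78 → 0 °C; then 1 M HCl, THF, 0 °C
Reagents that add atoms: none
Why: EtAlCl2 activates the ynoate, whose β-carbon (the methyl-bearing alkyne carbon) is attacked by the terminal CH2 of silyl dienol ether 3 (Mukaiyama–Michael step) to give an aluminium allenoate and a silyloxy-allyl cation, and the allenoate α-carbon then closes onto the tertiary C(CH3)2 terminus, so that the CH2–C(CH3)= bond and the =C(CO2Et)–C(CH3)2 bond arise in one operation; a concerted but strongly asynchronous Diels–Alder transition state is the limiting alternative and leads to the same adduct 5. The closest known reaction types are the Lewis-acid-promoted Diels–Alder (double Michael) reactions of hindered 4,4-disubstituted 2-silyloxydienes with enones and the cycloadditions of 2-silyloxydienes with alkynoates. The single carbocycle is closed in a formal [4+2] mode (second bond by 6-endo attack on the allyl cation) and delivers at once the tetrasubstituted ring double bond, all three ring methyl groups, the ring oxygen on the correct carbon and the exocyclic carbon at the ester level. No stereocentre is formed (5 and 6 are achiral), so only regio- and chemoselectivity are needed. Regiochemistry (oxygen-bearing carbon para to the ester-bearing carbon) follows from pairing the nucleophilic enol-ether CH2 with the electrophilic ynoate β-carbon; a cyclobutene from competing 1,2-closure should reopen to the same zwitterion on warming, the low temperature avoids the 1,5-hydrogen shift that the cis-methyl diene would suffer on heating, and brief cold acid hydrolysis of the enol ether should leave the β,γ-unsaturated ketone unconjugated.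

Step 3
Reactants: 6 ethyl 2,6,6-trimethyl-4-oxocyclohex-1-ene-1-carboxylate
Product: 7 ethyl (4R)-4-hydroxy-2,6,6-trimethylcyclohex-1-ene-1-carboxylate
Conditions: (R)-selective ketoreductase, NADP+ (cat.), i-PrOH, phosphate buffer pH 7, 30 °C
Reagents that add atoms: none
Why: Enzymatic ketone reduction with cofactor recycling, in which the active site distinguishes the CH2–C(CH3)2 flank from the CH2–C(CH3)= flank and delivers hydride to one carbonyl face, should set the (R)-carbinol centre common to both end groups under neutral conditions that do not move the ring double bond (close precedent: biocatalytic reductions of 2,2,6-trimethylcyclohexane-1,4-diones to the same hydroxylated end-group precursors).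

Step 4
Reactants: 7 ethyl (4R)-4-hydroxy-2,6,6-trimethylcyclohex-1-ene-1-carboxylate
Product: 8 ethyl (4R)-4-{[tert-butyl(dimethyl)silyl]oxy}-2,6,6-trimethylcyclohex-1-ene-1-carboxylate
Conditions: TBSCl, imidazole, DMF, rt
Reagents that add atoms: tert-butyl(chloro)dimethylsilane (TBSCl), CC(C)(C)[Si](C)(C)Cl
Why: Standard silylation of a secondary alcohol, which does not touch the stereocentre.

Step 5
Reactants: 8 ethyl (4R)-4-{[tert-butyl(dimethyl)silyl]oxy}-2,6,6-trimethylcyclohex-1-ene-1-carboxylate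
Product: 9 [(4R)-4-{[tert-butyl(dimethyl)silyl]oxy}-2,6,6-trimethylcyclohex-1-en-1-yl]methanol
Conditions: iBu2AlH, CH2Cl2, −78 → 0 °C; aq. potassium sodium tartrate
Reagents that add atoms: none
Why: 1,2-Reduction of the hindered conjugated ester by the aluminium hydride should give the allylic alcohol and leave the silyl ether intact.

Step 6
Reactants: 9 [(4R)-4-{[tert-butyl(dimethyl)silyl]oxy}-2,6,6-trimethylcyclohex-1-en-1-yl]methanol
Product: 10 (4R)-4-{[tert-butyl(dimethyl)silyl]oxy}-2,6,6-trimethylcyclohex-1-ene-1-carbaldehyde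
Conditions: MnO2, CH2Cl2, rt
Reagents that add atoms: none
Why: Selective oxidation of an allylic alcohol by MnO2 should give the enal without affecting the silyl ether.

Step 7
Reactants: 10 (4R)-4-{[tert-butyl(dimethyl)silyl]oxy}-2,6,6-trimethylcyclohex-1-ene-1-carbaldehyde
Product: 11 tert-butyl{[(1R)-4-ethynyl-3,5,5-trimethylcyclohex-3-en-1-yl]oxy}dimethylsilane
Conditions: Me3SiCHN2, LiN(iPr)2, THF, −78 °C → rt
Reagents that add atoms: (trimethylsilyl)diazomethane, C[Si](C)(C)C=[N+]=[N-]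
Why: Colvin rearrangement (addition of the lithiated diazo reagent, Peterson-type elimination, loss of N2 and 1,2-hydrogen shift of the alkylidene carbene) should give the terminal alkyne under aprotic conditions that avoid conjugate addition to the enal.

Step 8
Reactants: 12 ethyl acetoacetate (ethyl 3-oxobutanoate)
Product: 13 ethyl (2E)-3-{[(trifluoromethyl)sulfonyl]oxy}but-2-enoate
Conditions: Tf2O, aq. Me4NOH, hexane, 5 °C
Reagents that add atoms: trifluoromethanesulfonic anhydride, O=S(=O)(OS(=O)(=O)C(F)(F)F)C(F)(F)F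
Why: O-Triflation of the acetoacetate enolate under non-chelating tetraalkylammonium conditions should give the (E)-enol triflate (triflate trans to the ester), which fixes the later 9'-E geometry.

Step 9
Reactants: 11 tert-butyl{[(1R)-4-ethynyl-3,5,5-trimethylcyclohex-3-en-1-yl]oxy}dimethylsilane; 13 ethyl (2E)-3-{[(trifluoromethyl)sulfonyl]oxy}but-2-enoate
Product: 14 ethyl (2E)-5-[(4R)-4-{[tert-butyl(dimethyl)silyl]oxy}-2,6,6-trimethylcyclohex-1-en-1-yl]-3-methylpent-2-en-4-ynoate
Conditions: PdCl2(PPh3)2 (cat.), CuI (cat.), Et3N, THF, rt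
Reagents that add atoms: none
Why: Sonogashira coupling of the terminal alkyne with the electron-poor enol triflate should form the C-8'–C-9' bond with retention of the alkene geometry.

Step 10
Reactants: 14 ethyl (2E)-5-[(4R)-4-{[tert-butyl(dimethyl)silyl]oxy}-2,6,6-trimethylcyclohex-1-en-1-yl]-3-methylpent-2-en-4-ynoate
Product: 15 (2E)-5-[(4R)-4-{[tert-butyl(dimethyl)silyl]oxy}-2,6,6-trimethylcyclohex-1-en-1-yl]-3-methylpent-2-en-4-yn-1-ol
Conditions: iBu2AlH, CH2Cl2, −78 °C
Reagents that add atoms: none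
Why: 1,2-Reduction of the conjugated ester should give the allylic alcohol without touching the enyne.

Step 11
Reactants: 15 (2E)-5-[(4R)-4-{[tert-butyl(dimethyl)silyl]oxy}-2,6,6-trimethylcyclohex-1-en-1-yl]-3-methylpent-2-en-4-yn-1-ol
Product: 17 {(2E)-5-[(4R)-4-{[tert-butyl(dimethyl)silyl]oxy}-2,6,6-trimethylcyclohex-1-en-1-yl]-3-methylpent-2-en-4-yn-1-yl}(triphenyl)phosphonium bromide, via allylic bromide 16 (not isolated)
Conditions: CBr4, PPh3, CH2Cl2, 0 °C; then PPh3, EtOAc, rt
Reagents that add atoms: carbon tetrabromide, BrC(Br)(Br)Br; triphenylphosphine, c1ccc(cc1)P(c1ccccc1)c1ccccc1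
Why: Appel bromination under neutral conditions that spare the silyl ether, followed by SN2 quaternisation of triphenylphosphine, should give the allylic phosphonium salt.

Step 12
Reactants: 17 {(2E)-5-[(4R)-4-{[tert-butyl(dimethyl)silyl]oxy}-2,6,6-trimethylcyclohex-1-en-1-yl]-3-methylpent-2-en-4-yn-1-yl}(triphenyl)phosphonium bromide; 18 (2E,4E,6E)-2,7-dimethylocta-2,4,6-trienedial
Product: 20 (2E,4E,6E,8E,10E)-13-[(4R)-4-{[tert-butyl(dimethyl)silyl]oxy}-2,6,6-trimethylcyclohex-1-en-1-yl]-2,7,11-trimethyltrideca-2,4,6,8,10-pentaen-12-ynal, via phosphorus ylide 19 (not isolated)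
Conditions: NaOMe, CH2Cl2–MeOH, 0 °C → rt (18 in excess); then heptane, 80 °C
Reagents that add atoms: none
Why: Wittig olefination of the allylic ylide with one aldehyde group of the excess dialdehyde should give the C25 polyenal, and the new C-11'=C-12' bond, formed as an E/Z mixture, should equilibrate to E on heating.

Step 13
Reactants: 9 [(4R)-4-{[tert-butyl(dimethyl)silyl]oxy}-2,6,6-trimethylcyclohex-1-en-1-yl]methanol
Product: 21 [(1R,4S,6R)-4-{[tert-butyl(dimethyl)silyl]oxy}-2,2,6-trimethyl-7-oxabicyclo[4.1.0]heptan-1-yl]methanol (oxirane trans to the silyloxy group)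
Conditions: Ti(OiPr)4 (cat.), D-(−)-diethyl tartrate (cat.), t-BuOOH, 4 Å molecular sieves, CH2Cl2, −20 °C
Reagents that add atoms: tert-butyl hydroperoxide, CC(C)(C)OO
Why: Sharpless asymmetric epoxidation of the tetrasubstituted allylic alcohol should deliver oxygen to the face selected by D-(−)-diethyl tartrate, which is also the face anti to the bulky silyloxy group (matched case), and so set both oxirane carbons.

Step 14
Reactants: 21 [(1R,4S,6R)-4-{[tert-butyl(dimethyl)silyl]oxy}-2,2,6-trimethyl-7-oxabicyclo[4.1.0]heptan-1-yl]methanol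
Product: 22 (1S,4S,6R)-4-{[tert-butyl(dimethyl)silyl]oxy}-2,2,6-trimethyl-7-oxabicyclo[4.1.0]heptane-1-carbaldehyde
Conditions: Dess–Martin periodinane, CH2Cl2, rt
Reagents that add atoms: none
Why: Dess–Martin oxidation of the hindered primary alcohol should give the epoxy aldehyde, whose α-carbon is quaternary and cannot epimerise.

Step 15
Reactants: 22 (1S,4S,6R)-4-{[tert-butyl(dimethyl)silyl]oxy}-2,2,6-trimethyl-7-oxabicyclo[4.1.0]heptane-1-carbaldehyde
Product: 23 (3E)-4-[(1S,4S,6R)-4-{[tert-butyl(dimethyl)silyl]oxy}-2,2,6-trimethyl-7-oxabicyclo[4.1.0]heptan-1-yl]but-3-en-2-one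
Conditions: Ph3P=CHC(O)CH3, toluene, 90 °C
Reagents that add atoms: 1-(triphenyl-λ5-phosphanylidene)propan-2-one, CC(=O)C=P(c1ccccc1)(c1ccccc1)c1ccccc1
Why: Wittig olefination with a stabilised ylide should give the (E)-enone under neutral conditions that leave the oxirane intact.

Step 16
Reactants: 23 (3E)-4-[(1S,4S,6R)-4-{[tert-butyl(dimethyl)silyl]oxy}-2,2,6-trimethyl-7-oxabicyclo[4.1.0]heptan-1-yl]but-3-en-2-one
Product: 24 (3E)-4-[(1S,2S,4S)-4-{[tert-butyl(dimethyl)silyl]oxy}-1,2-dihydroxy-2,6,6-trimethylcyclohexyl]but-3-en-2-one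
Conditions: HClO4 (cat.), THF–H2O, 0 °C
Reagents that add atoms: water, O
Why: Acid-catalysed epoxide hydrolysis should open the protonated oxirane at the methyl-bearing C-5 (tertiary, less hindered and remote from the electron-poor enone, whereas C-6 is flanked by the quaternary carbon and deactivated by the enone) with water entering anti to the departing oxygen, so that C-5 is inverted (5-OH cis to the C-3 oxygen and trans to 6-OH) and C-6 keeps its configuration.

Step 17
Reactants: 24 (3E)-4-[(1S,2S,4S)-4-{[tert-butyl(dimethyl)silyl]oxy}-1,2-dihydroxy-2,6,6-trimethylcyclohexyl]but-3-en-2-one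
Product: 25 ethyl (2E,4E)-5-[(1S,2S,4S)-4-{[tert-butyl(dimethyl)silyl]oxy}-1,2-dihydroxy-2,6,6-trimethylcyclohexyl]-3-methylpenta-2,4-dienoate
Conditions: (EtO)2P(O)CH2CO2Et, NaH (excess), THF, 0 → 50 °C
Reagents that add atoms: triethyl phosphonoacetate, CCOC(=O)CP(=O)(OCC)OCC
Why: Horner–Wadsworth–Emmons olefination of the methyl ketone should give the (2E)-dienoate as the main isomer (the minor 9Z isomer is removed by chromatography), the tertiary hydroxyl groups being only deprotonated reversibly.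

Step 18
Reactants: 25 ethyl (2E,4E)-5-[(1S,2S,4S)-4-{[tert-butyl(dimethyl)silyl]oxy}-1,2-dihydroxy-2,6,6-trimethylcyclohexyl]-3-methylpenta-2,4-dienoate
Product: 26 (1S,2S,4S)-4-{[tert-butyl(dimethyl)silyl]oxy}-1-[(1E,3E)-5-hydroxy-3-methylpenta-1,3-dien-1-yl]-2,6,6-trimethylcyclohexane-1,2-diol
Conditions: iBu2AlH (excess), CH2Cl2, −78 °C
Reagents that add atoms: none
Why: 1,2-Reduction of the dienoate should give the primary dienol without affecting the tertiary diol or the silyl ether.

Step 19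
Reactants: 26 (1S,2S,4S)-4-{[tert-butyl(dimethyl)silyl]oxy}-1-[(1E,3E)-5-hydroxy-3-methylpenta-1,3-dien-1-yl]-2,6,6-trimethylcyclohexane-1,2-diol
Product: 28 {(2E,4E)-5-[(1S,2S,4S)-4-{[tert-butyl(dimethyl)silyl]oxy}-1,2-dihydroxy-2,6,6-trimethylcyclohexyl]-3-methylpenta-2,4-dien-1-yl}(triphenyl)phosphonium bromide, via dienyl bromide 27 (not isolated)
Conditions: CBr4, PPh3, CH2Cl2, −20 °C; then PPh3, EtOAc, rt
Reagents that add atoms: carbon tetrabromide, BrC(Br)(Br)Br; triphenylphosphine, c1ccc(cc1)P(c1ccccc1)c1ccccc1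
Why: Appel bromination at low temperature should convert only the primary allylic alcohol (the tertiary alcohols do not react), and the labile dienyl bromide is trapped at once by triphenylphosphine.

Step 20
Reactants: 28 {(2E,4E)-5-[(1S,2S,4S)-4-{[tert-butyl(dimethyl)silyl]oxy}-1,2-dihydroxy-2,6,6-trimethylcyclohexyl]-3-methylpenta-2,4-dien-1-yl}(triphenyl)phosphonium bromide; 20 (2E,4E,6E,8E,10E)-13-[(4R)-4-{[tert-butyl(dimethyl)silyl]oxy}-2,6,6-trimethylcyclohex-1-en-1-yl]-2,7,11-trimethyltrideca-2,4,6,8,10-pentaen-12-ynal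
Product: 30 (3S,5S,6S,3'R)-3,3'-bis-O-[tert-butyl(dimethyl)silyl]-7',8'-didehydro-5,6-dihydro-β,β-carotene-3,5,6,3'-tetrol, via phosphorus ylide 29 (not isolated)
Conditions: NaOMe, CH2Cl2–MeOH, rt; then EtOAc, 70 °C
Reagents that add atoms: none
Why: Wittig olefination of the dienyl ylide with the C25 polyenal should form the C-11=C-12 bond and complete the C40 chain, the E/Z mixture at the new bond equilibrating to all-E on heating while all stereocentres stay untouched.

Step 21
Reactants: 30 (3S,5S,6S,3'R)-3,3'-bis-O-[tert-butyl(dimethyl)silyl]-7',8'-didehydro-5,6-dihydro-β,β-carotene-3,5,6,3'-tetrol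
Product: 31 (3S,5S,6S,3'R)-7',8'-didehydro-5,6-dihydro-β,β-carotene-3,5,6,3'-tetrol (CNP0160593.1)
Conditions: Bu4NF, THF, rt
Reagents that add atoms: none
Why: Fluoride-mediated cleavage of both secondary silyl ethers under non-acidic conditions should release the tetrol without ionising the tertiary allylic 6-OH or isomerising the polyene.

## Compound list

1 | mesityl oxide (4-methylpent-3-en-2-one) | CC(C)=CC(C)=O | starting material
2 | lithium 4-methylpenta-1,3-dien-2-olate | [Li+].[O-]C(=C)C=C(C)C | intermediate (not isolated)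
3 | tert-butyl(dimethyl)[(4-methylpenta-1,3-dien-2-yl)oxy]silane | C=C(O[Si](C)(C)C(C)(C)C)C=C(C)C | intermediate
4 | ethyl but-2-ynoate | CC#CC(=O)OCC | starting material
5 | ethyl 4-{[tert-butyl(dimethyl)silyl]oxy}-2,6,6-trimethylcyclohexa-1,4-diene-1-carboxylate | CCOC(=O)C1=C(C)CC(O[Si](C)(C)C(C)(C)C)=CC1(C)C | intermediate (not isolated)
6 | ethyl 2,6,6-trimethyl-4-oxocyclohex-1-ene-1-carboxylate | CCOC(=O)C1=C(C)CC(=O)CC1(C)C | intermediate
7 | ethyl (4R)-4-hydroxy-2,6,6-trimethylcyclohex-1-ene-1-carboxylate | CC1=C(C(=O)OCC)C(C)(C)C[C@H](O)C1 | intermediate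
8 | ethyl (4R)-4-{[tert-butyl(dimethyl)silyl]oxy}-2,6,6-trimethylcyclohex-1-ene-1-carboxylate | CC1=C(C(=O)OCC)C(C)(C)C[C@H](O[Si](C)(C)C(C)(C)C)C1 | intermediate
9 | [(4R)-4-{[tert-butyl(dimethyl)silyl]oxy}-2,6,6-trimethylcyclohex-1-en-1-yl]methanol | CC1=C(CO)C(C)(C)C[C@H](O[Si](C)(C)C(C)(C)C)C1 | intermediate
10 | (4R)-4-{[tert-butyl(dimethyl)silyl]oxy}-2,6,6-trimethylcyclohex-1-ene-1-carbaldehyde | CC1=C(C=O)C(C)(C)C[C@H](O[Si](C)(C)C(C)(C)C)C1 | intermediate
11 | tert-butyl{[(1R)-4-ethynyl-3,5,5-trimethylcyclohex-3-en-1-yl]oxy}dimethylsilane | CC1=C(C#C)C(C)(C)C[C@H](O[Si](C)(C)C(C)(C)C)C1 | intermediate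
12 | ethyl acetoacetate (ethyl 3-oxobutanoate) | CC(=O)CC(=O)OCC | starting material
13 | ethyl (2E)-3-{[(trifluoromethyl)sulfonyl]oxy}but-2-enoate | C/C(=C\C(=O)OCC)OS(=O)(=O)C(F)(F)F | intermediate
14 | ethyl (2E)-5-[(4R)-4-{[tert-butyl(dimethyl)silyl]oxy}-2,6,6-trimethylcyclohex-1-en-1-yl]-3-methylpent-2-en-4-ynoate | CC1=C(C#C/C(C)=C/C(=O)OCC)C(C)(C)C[C@H](O[Si](C)(C)C(C)(C)C)C1 | intermediate
15 | (2E)-5-[(4R)-4-{[tert-butyl(dimethyl)silyl]oxy}-2,6,6-trimethylcyclohex-1-en-1-yl]-3-methylpent-2-en-4-yn-1-ol | CC1=C(C#C/C(C)=C/CO)C(C)(C)C[C@H](O[Si](C)(C)C(C)(C)C)C1 | intermediate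
16 | {[(1R)-4-[(3E)-5-bromo-3-methylpent-3-en-1-yn-1-yl]-3,5,5-trimethylcyclohex-3-en-1-yl]oxy}(tert-butyl)dimethylsilane | CC1=C(C#C/C(C)=C/CBr)C(C)(C)C[C@H](O[Si](C)(C)C(C)(C)C)C1 | intermediate (not isolated)
17 | {(2E)-5-[(4R)-4-{[tert-butyl(dimethyl)silyl]oxy}-2,6,6-trimethylcyclohex-1-en-1-yl]-3-methylpent-2-en-4-yn-1-yl}(triphenyl)phosphonium bromide | CC1=C(C#C/C(C)=C/C[P+](c2ccccc2)(c2ccccc2)c2ccccc2)C(C)(C)C[C@H](O[Si](C)(C)C(C)(C)C)C1.[Br-] | intermediate
18 | (2E,4E,6E)-2,7-dimethylocta-2,4,6-trienedial | O=C/C(C)=C/C=C/C=C(C)/C=O | starting material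
19 | ylide of 17, {(2E)-5-[(4R)-4-{[tert-butyl(dimethyl)silyl]oxy}-2,6,6-trimethylcyclohex-1-en-1-yl]-3-methylpent-2-en-4-yn-1-ylidene}(triphenyl)-λ5-phosphane | CC1=C(C#C/C(C)=C/C=P(c2ccccc2)(c2ccccc2)c2ccccc2)C(C)(C)C[C@H](O[Si](C)(C)C(C)(C)C)C1 | intermediate (not isolated)
20 | (2E,4E,6E,8E,10E)-13-[(4R)-4-{[tert-butyl(dimethyl)silyl]oxy}-2,6,6-trimethylcyclohex-1-en-1-yl]-2,7,11-trimethyltrideca-2,4,6,8,10-pentaen-12-ynal | CC1=C(C#C/C(C)=C/C=C/C(C)=C/C=C/C=C(C)/C=O)C(C)(C)C[C@H](O[Si](C)(C)C(C)(C)C)C1 | intermediate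
21 | [(1R,4S,6R)-4-{[tert-butyl(dimethyl)silyl]oxy}-2,2,6-trimethyl-7-oxabicyclo[4.1.0]heptan-1-yl]methanol | OC[C@@]12O[C@]1(C)C[C@@H](O[Si](C)(C)C(C)(C)C)CC2(C)C | intermediate
22 | (1S,4S,6R)-4-{[tert-butyl(dimethyl)silyl]oxy}-2,2,6-trimethyl-7-oxabicyclo[4.1.0]heptane-1-carbaldehyde | O=C[C@@]12O[C@]1(C)C[C@@H](O[Si](C)(C)C(C)(C)C)CC2(C)C | intermediate
23 | (3E)-4-[(1S,4S,6R)-4-{[tert-butyl(dimethyl)silyl]oxy}-2,2,6-trimethyl-7-oxabicyclo[4.1.0]heptan-1-yl]but-3-en-2-one | CC(=O)/C=C/[C@@]12O[C@]1(C)C[C@@H](O[Si](C)(C)C(C)(C)C)CC2(C)C | intermediate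
24 | (3E)-4-[(1S,2S,4S)-4-{[tert-butyl(dimethyl)silyl]oxy}-1,2-dihydroxy-2,6,6-trimethylcyclohexyl]but-3-en-2-one | CC(=O)/C=C/[C@]1(O)C(C)(C)C[C@H](O[Si](C)(C)C(C)(C)C)C[C@]1(C)O | intermediate
25 | ethyl (2E,4E)-5-[(1S,2S,4S)-4-{[tert-butyl(dimethyl)silyl]oxy}-1,2-dihydroxy-2,6,6-trimethylcyclohexyl]-3-methylpenta-2,4-dienoate | CCOC(=O)/C=C(C)/C=C/[C@]1(O)C(C)(C)C[C@H](O[Si](C)(C)C(C)(C)C)C[C@]1(C)O | intermediate
26 | (1S,2S,4S)-4-{[tert-butyl(dimethyl)silyl]oxy}-1-[(1E,3E)-5-hydroxy-3-methylpenta-1,3-dien-1-yl]-2,6,6-trimethylcyclohexane-1,2-diol | OC/C=C(C)/C=C/[C@]1(O)C(C)(C)C[C@H](O[Si](C)(C)C(C)(C)C)C[C@]1(C)O | intermediate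
27 | (1S,2S,4S)-1-[(1E,3E)-5-bromo-3-methylpenta-1,3-dien-1-yl]-4-{[tert-butyl(dimethyl)silyl]oxy}-2,6,6-trimethylcyclohexane-1,2-diol | BrC/C=C(C)/C=C/[C@]1(O)C(C)(C)C[C@H](O[Si](C)(C)C(C)(C)C)C[C@]1(C)O | intermediate (not isolated)
28 | {(2E,4E)-5-[(1S,2S,4S)-4-{[tert-butyl(dimethyl)silyl]oxy}-1,2-dihydroxy-2,6,6-trimethylcyclohexyl]-3-methylpenta-2,4-dien-1-yl}(triphenyl)phosphonium bromide | [Br-].c1ccccc1[P+](c1ccccc1)(c1ccccc1)C/C=C(C)/C=C/[C@]1(O)C(C)(C)C[C@H](O[Si](C)(C)C(C)(C)C)C[C@]1(C)O | intermediate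
29 | ylide of 28, {(2E,4E)-5-[(1S,2S,4S)-4-{[tert-butyl(dimethyl)silyl]oxy}-1,2-dihydroxy-2,6,6-trimethylcyclohexyl]-3-methylpenta-2,4-dien-1-ylidene}(triphenyl)-λ5-phosphane | c1ccccc1P(c1ccccc1)(c1ccccc1)=C/C=C(C)/C=C/[C@]1(O)C(C)(C)C[C@H](O[Si](C)(C)C(C)(C)C)C[C@]1(C)O | intermediate (not isolated)
30 | (3S,5S,6S,3'R)-3,3'-bis-O-[tert-butyl(dimethyl)silyl]-7',8'-didehydro-5,6-dihydro-β,β-carotene-3,5,6,3'-tetrol | CC1=C(C#C/C(C)=C/C=C/C(C)=C/C=C/C=C(C)/C=C/C=C(C)/C=C/[C@]2(O)C(C)(C)C[C@H](O[Si](C)(C)C(C)(C)C)C[C@]2(C)O)C(C)(C)C[C@H](O[Si](C)(C)C(C)(C)C)C1 | intermediate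
31 | (3S,5S,6S,3'R)-7',8'-didehydro-5,6-dihydro-β,β-carotene-3,5,6,3'-tetrol (CNP0160593.1) | CC1=C(C#C/C(C)=C/C=C/C(C)=C/C=C/C=C(C)/C=C/C=C(C)/C=C/[C@]2(O)C(C)(C)C[C@H](O)C[C@]2(C)O)C(C)(C)C[C@H](O)C1 | target

## Step count and risks

Total step count: 21.
Longest linear sequence: 14 steps (steps 1–5 and 13–21).

Steps most likely to fail:

1. Step 2. The stepwise cycloaddition may stall after the first C–C bond or at a vinylcyclobutene, or the hindered diene may be lost by protodesilylation and oligomerisation before the ring closes. The fallback sets out from mesityl oxide 1 and ethyl acetoacetate 12. ZnCl2-catalysed Michael addition and aldol condensation (toluene, reflux, water separator) should give racemic ethyl 2,6,6-trimethyl-4-oxocyclohex-2-ene-1-carboxylate F1. Ketalisation with ethane-1,2-diol and TsOH then moves the double bond into conjugation with the ester and gives ethyl 7,9,9-trimethyl-1,4-dioxaspiro[4.5]dec-7-ene-8-carboxylate F2. Mild transketalisation (pyridinium tosylate, wet acetone, rt) comes back to the route at keto ester 6.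

2. Step 3. The enzyme may give insufficient enantioselectivity, or the ring double bond may migrate into conjugation with the ketone in the buffer before reduction. The fallback sets out from 6. Reduction with NaBH4 and CeCl3·7H2O in MeOH at −78 °C should give racemic ethyl 4-hydroxy-2,6,6-trimethylcyclohex-1-ene-1-carboxylate F3. Lipase-catalysed acetylation (Burkholderia cepacia lipase, vinyl acetate, t-BuOMe) is expected to acylate the (R)-alcohol (the CH2–C(CH3)2 flank acting as the large group) to ethyl (4R)-4-acetoxy-2,6,6-trimethylcyclohex-1-ene-1-carboxylate F4 and to leave ethyl (4S)-4-hydroxy-2,6,6-trimethylcyclohex-1-ene-1-carboxylate F5. After separation, F5 is converted into more F4 by Mitsunobu inversion (AcOH, PPh3, diisopropyl azodicarboxylate). Ethanolysis of F4 (K2CO3, EtOH) comes back to the route at 7.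

3. Step 16. Water may attack the other oxirane carbon or attack with incomplete inversion, and the silyl ether may be lost under the acid. The fallback sets out from epoxy enone 23 and fixes regio- and stereochemistry by a tether.
   - Bu4NF should give (3E)-4-[(1S,4S,6R)-4-hydroxy-2,2,6-trimethyl-7-oxabicyclo[4.1.0]heptan-1-yl]but-3-en-2-one F6.
   - Boc2O and DMAP should give its 4-O-(tert-butoxycarbonyl) derivative F7.
   - BF3·OEt2 (CH2Cl2, −40 °C) should make the carbonate carbonyl oxygen open the oxirane at C-5 from the face of the C-3 oxygen, the only face it can reach, with inversion and loss of the tert-butyl group. This gives the bridged cyclic 3,5-carbonate with free 6-OH, (3E)-4-[3,5-O-carbonyl-(3S,5S,6S)-3,5,6-trihydroxy-2,2,6-trimethylcyclohexyl]but-3-en-2-one (carotenoid-type locants) F8.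
   - K2CO3 in MeOH should cleave the carbonate to (3E)-4-[(1S,2S,4S)-1,2,4-trihydroxy-2,6,6-trimethylcyclohexyl]but-3-en-2-one F9.
   - TBSCl and imidazole silylate only the secondary hydroxyl group, which comes back to the route at 24.

Further compounds
F1 | step 2 | ethyl 2,6,6-trimethyl-4-oxocyclohex-2-ene-1-carboxylate (racemic) | CCOC(=O)C1C(C)=CC(=O)CC1(C)C
F2 | step 2 | ethyl 7,9,9-trimethyl-1,4-dioxaspiro[4.5]dec-7-ene-8-carboxylate | CCOC(=O)C1=C(C)CC2(CC1(C)C)OCCO2
F3 | step 3 | ethyl 4-hydroxy-2,6,6-trimethylcyclohex-1-ene-1-carboxylate (racemic) | CC1=C(C(=O)OCC)C(C)(C)CC(O)C1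
F4 | step 3 | ethyl (4R)-4-acetoxy-2,6,6-trimethylcyclohex-1-ene-1-carboxylate | CC1=C(C(=O)OCC)C(C)(C)C[C@H](OC(C)=O)C1
F5 | step 3 | ethyl (4S)-4-hydroxy-2,6,6-trimethylcyclohex-1-ene-1-carboxylate | CC1=C(C(=O)OCC)C(C)(C)C[C@@H](O)C1
F6 | step 16 | (3E)-4-[(1S,4S,6R)-4-hydroxy-2,2,6-trimethyl-7-oxabicyclo[4.1.0]heptan-1-yl]but-3-en-2-one | CC(=O)/C=C/[C@@]12O[C@]1(C)C[C@@H](O)CC2(C)C
F7 | step 16 | 4-O-(tert-butoxycarbonyl) derivative of F6 (tert-butyl carbonate of the ring hydroxyl group) | CC(=O)/C=C/[C@@]12O[C@]1(C)C[C@@H](OC(=O)OC(C)(C)C)CC2(C)C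
F8 | step 16 | bridged cyclic 3,5-carbonate of the (3S,5S,6S)-triol enone, 6-OH free (2,4-dioxabicyclo[3.3.1]nonan-3-one core) | CC(=O)/C=C/[C@]1(O)C(C)(C)C[C@@H]2OC(=O)O[C@@]1(C)C2
F9 | step 16 | (3E)-4-[(1S,2S,4S)-1,2,4-trihydroxy-2,6,6-trimethylcyclohexyl]but-3-en-2-one | CC(=O)/C=C/[C@]1(O)C(C)(C)C[C@H](O)C[C@]1(C)O
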